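## Structural features

The target 26 (heavy atoms numbered 1–32 in the order of its SMILES string) has six rings. An α,β-unsaturated δ-lactone (ring A: C2, O4, C5, C7, C8, C9) is spiro-linked at C9 to cyclohexane ring B (C9, C10, C11, C12, C21, C22). Ring B is cis-fused through C12–C21 to cyclopentane ring C (C12, C21, C20, C18, C25). Ring C spans two bridges of a bicyclo[2.2.2]octan-2-one (bridgeheads C14 and C25; bridges C12–C13, C16(=O)–C18 and C30–C31), and a γ-lactone (C25, C26, O27, C28, C30) is fused on the C25–C30 bond.

There are nine stereocentres. Five are all-carbon quaternary (C9, C12, C14, C18, C25), three of them contiguous (C18–C25–C12), and C22 is a tertiary carbinol next to the spiro carbon.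

The C31 hydroxyl is β to both the C16 ketone and the C28 lactone carbonyl, so it is prone to retro-aldol cleavage and to β-elimination through C30. The unsaturated lactone is a base-labile Michael acceptor, and the C22 carbinol beside quaternary C9 can fragment or dehydrate under acid.

The real difficulty is the crowded cage with its absolute configuration, followed by the late spiro centre C9 beside C22. The key step uses three features of the cage:
- C16, C18, C25, C12, C13 and C14, with O17 and the methyls C15 and C19, are a dearomatized 2,6-dimethylphenol.
- The C30–C31 bridge carries C28, which is tied back to bridgehead C25 through C26–O27, so the bridge is an acrylate delivered across C25 and C14 from a benzylic ester.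
- The C20 methylene on C18, followed by C21 and C22, is the trace of an ortho-Claisen shift of a but-3-en-2-yl ether.

## Logic of the disconnections

**26 ⇒ 25.** Only the O32–Si bond is added. The C31 hydroxyl has to be masked whenever base, hydride or oxidant is used, because it is β to two carbonyls. The forward unmasking must therefore be non-basic.

**25 ⇒ 24.** C9–C22 and O4–C2 are cut together, which opens rings A and B. Both bonds start from the C9=C2 alkene of a dienoic acid: C9 is the π-nucleophile toward the C22 carbonyl and C2 is the cation taken by the carboxyl oxygen. This removes the spiro centre, the tertiary carbinol and two rings, leaving a methyl ketone on ring C and an open chain. The forward step needs a chair closure that puts O24 and C2 trans, a (Z) C7=C8 bond, and the C21 epimer whose acetyl group is cis to C11.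

**24 ⇒ 22 ⇒ 21.** The C7=C8 bond is cut (a two-carbon phosphonate olefination, then ester cleavage). The gain is an α-alkylidene aldehyde. The demand is (Z)-selectivity and an olefination reagent that ignores two ketones and a lactone.

**21 ⇒ 20 ⇒ 19 ⇒ 18, and 16 ⇒ 15.** C9=C2 is traced back to a C9–C2 aldol bond between the side-chain ester enolate and a three-carbon ketone, with C8 moved from ester to aldehyde level by reduction and re-oxidation. The gain is a plain methyl ester chain, the same one that is present from the first step. The demand is that the aldol precedes ring C formation (no ketone present yet), and that a reduce-all/re-oxidize-all pair is accepted because no hydride separates the methyl ester from the lactone.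

**18 ⇒ 16.** C12–C21 and C22–O24 are cut. C12 is a tertiary radical reachable from the C12=C13 alkene by hydrogen-atom transfer, and C21=C22 of the butenyl group sits five atoms away. Ring C and quaternary C12 disappear, leaving the bicyclooctene with its butenyl side arm. The demand is that cyclization outruns oxygen capture at C12.

**15 ⇒ 14 ⇒ 13.** O32–Si and then C31–O are cut back to C31–B. Boron survives the thermolysis and is replaced by oxygen with retention, so the C31 configuration is decided in the cycloaddition.

**13 ⇒ 11 (through 12).** C25–C30, C14–C31 and C18–C20 are cut. The cage and the lactone fall back to a flat pentasubstituted arene carrying an ester-tethered dienophile and a chiral allylic ether; two rings, three skeletal bonds and five stereocentres are removed at once. The demands are chirality transfer in the sigmatropic shift, addition of the dienophile to the diene face anti to the butenyl group, and endo orientation of the ester carbonyl.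

**11 ⇒ 10 ⇒ 8 + 9.** B–C31 and the ester bond C28–O27 are cut. The dienophile is assembled on the substrate from a three-carbon ynoic acid, so no separate borylated acid has to be made. The demand is syn borylation giving the (E)-alkene.

**8 ⇒ 7 ⇒ 5 + 6.** C26 is returned to the aldehyde level, and the O17–C22 ether bond is cut. The ether is made with inversion from the commercial allylic alcohol while C26 is still an aldehyde, so the phenol is the only hydroxyl present. The demand is clean SN2 etherification of a di-ortho-substituted phenol.

**5 ⇒ 4 ⇒ 3 ⇒ 1 + 2.** C25–C26 (formylation at the only free ring position type) and C12–C11 (para acylation, then removal of the benzylic oxygen) are cut. The arene is reduced to two bulk chemicals.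

## Other disconnections considered

**Alternative 1:** The cut is C18–C20, C12–C21 and C10–C11, which strips rings B and C from a preformed bicyclo[2.2.2]octanone A3 carrying an exocyclic (phenylsulfonyl)methylidene at C12 and a ketal at C31. In the forward key step the C16-ketone enolate would add through C18 to divinyl ketone A2; the resulting enolate would attack C12 of the vinyl sulfone through C21 (ring C); the α-sulfonyl carbanion at C11 would then close ring B on the remaining enone carbon C10, giving isotwistane A1.
- In favour: three C–C bonds, two rings and the centres C18, C12 and C21 are formed in one operation by conjugate additions of a well-understood kind. The first addition is reversible, so only the C18 epimer able to cyclize is drained. Ring B arrives with a C22 carbonyl ready for methyl addition.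
- Against: A3 already contains both bridgehead quaternary carbons and must be made in enantioenriched form by other means. C30 is a bare methylene, so C28, the lactone and the C31 carbinol configuration all remain to be installed next to a ketone. The spiro lactone must be built on C9 by double functionalization α to C22, the sulfone must be removed, and A2 polymerizes readily.
- Comparison: on rings B and C this route is the better one, because C21 is fixed inside the cascade, whereas the chosen plan leaves C21 open until ring B closes. On the cage and the γ-lactone it is weaker, since the chosen step makes both from an arene in one step. Mechanistically both are cascades with a final irreversible event. In step count it is probably no shorter once A3 and the lactone bridge are included.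

**Alternative 2:** The cut is C12–C13 and C16–C18 of the six-membered carbocycle, back to the cyclopentanone β-keto ester A6 (ring C, with C21 already present as an isopropenyl-bearing centre) and methacrolein A5. In the forward key step C12 would add to A5, and the only remaining enolizable position, C18, would close on the aldehyde to give the bicyclo[3.2.1]octan-8-one ketol A4.
- In favour: both quaternary bridgeheads C12 and C18 come from robust enolate chemistry with cheap reagents. The isopropenyl group is a masked C22 acetyl of fixed configuration, and absolute configuration can come from a chiral-pool cyclopentanone.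
- Against: A4 lacks the C30–C31 bridge, C14 is still tertiary, and C25 is a hindered bridging ketone. The C11 ester on a neopentyl carbon must be extended by three carbons for ring B, so many steps are left. The aldol is reversible.
- Comparison: as a single step this annulation is at least as reliable as the chosen cascade, and it is better on C21 and on the absence of any methyl-versus-butenyl facial question. It is much less convergent on structure, and step economy clearly favours the chosen plan.

**Alternative 3:** The cut is C25–C30 and C26–C28, a later stage of the same bicyclo[3.2.1]octane plan. Dichloroketene A8 would add across the exocyclic C25=C26 methylene of A9 to give the spiro α,α-dichlorocyclobutanone A7, whose four ring carbons are those of the γ-lactone.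
- In favour: ketene [2+2] cycloaddition is one of the few reactions that builds a quaternary carbon on a crowded 1,1-disubstituted alkene with intrinsic regiochemistry. The chlorines would direct a later oxygen insertion to the C26 side and would activate C30 for closure onto C31.
- Against: the ketene must approach the face over the three-carbon bridge, which is not obviously the open one. A7 still needs oxygen insertion, dechlorination, C30–C31 closure and control of C30 and C31, with several carbonyl groups to keep apart.
- Comparison: each operation is individually well precedented, and the route avoids the facial issue of the chosen cycloaddition, a point on which it is the better. It makes C25–C30 alone, over four or five steps, whereas the chosen step makes C25–C30, C14–C31 and the lactone at once, with regiochemistry fixed by the tether. Step economy again favours the chosen plan.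

Key step: step 8

Assumption: 16–20 are carried as C9 epimer mixtures and 17–19 as C22 carbinol epimers, centres that are erased later; from 17 onward the structures are drawn with the C21 configuration of the target, which step 12 does not guarantee but which is epimerizable once C22 is a ketone (from 20) and is the only one able to close ring B.

## Route

Step 1
Reactants: 1 2,6-dimethylphenol; 2 succinic anhydride
Product: 3 4-(4-hydroxy-3,5-dimethylphenyl)-4-oxobutanoic acid
Conditions: AlCl3 (3.3 equiv), PhNO2, 0 °C → rt; aq. HCl
Reagents that add atoms: none
Why: Friedel–Crafts acylation; both ortho positions carry methyl groups, so the acylium complex can only enter para to the hydroxyl, installing C11–C8 as one unit.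

Step 2
Reactants: 3 4-(4-hydroxy-3,5-dimethylphenyl)-4-oxobutanoic acid
Product: 4 methyl 4-(4-hydroxy-3,5-dimethylphenyl)butanoate
Conditions: H2 (3 atm), 10% Pd/C, MeOH, H2SO4 (cat.), 50 °C
Reagents that add atoms: methanol CO
Why: Acid-assisted hydrogenolysis of the para-hydroxyaryl ketone to the methylene should run alongside Fischer esterification in the same acidic methanol.

Step 3
Reactants: 4 methyl 4-(4-hydroxy-3,5-dimethylphenyl)butanoate
Product: 5 methyl 4-(2-formyl-4-hydroxy-3,5-dimethylphenyl)butanoate
Conditions: Cl2CHOMe (1.3 equiv), TiCl4 (2.5 equiv), CH2Cl2, 0 °C → rt; H2O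
Reagents that add atoms: dichloromethyl methyl ether COC(Cl)Cl; water O
Why: Rieche formylation; the two free ring positions are equivalent, each flanked by two alkyl groups and para to a third as in mesitylene, and the first formyl group deactivates the ring against a second.

Step 4
Reactants: 5 methyl 4-(2-formyl-4-hydroxy-3,5-dimethylphenyl)butanoate; 6 (R)-but-3-en-2-ol
Product: 7 methyl 4-{4-[(2S)-but-3-en-2-yloxy]-2-formyl-3,5-dimethylphenyl}butanoate
Conditions: PPh3, DIAD, THF, 0 °C → rt
Reagents that add atoms: none
Why: Mitsunobu etherification with SN2 inversion turns the (R)-alcohol into the (S)-aryl ether (the future C22); the formyl group makes the hindered phenol more acidic, and it is the only hydroxyl present at this stage.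

Step 5
Reactants: 7 methyl 4-{4-[(2S)-but-3-en-2-yloxy]-2-formyl-3,5-dimethylphenyl}butanoate
Product: 8 methyl 4-{4-[(2S)-but-3-en-2-yloxy]-2-(hydroxymethyl)-3,5-dimethylphenyl}butanoate
Conditions: NaBH4, MeOH/THF, 0 °C
Reagents that add atoms: none
Why: Chemoselective borohydride reduction of the aryl aldehyde; the methyl ester and the allylic aryl ether should be untouched at 0 °C.

Step 6
Reactants: 8 methyl 4-{4-[(2S)-but-3-en-2-yloxy]-2-(hydroxymethyl)-3,5-dimethylphenyl}butanoate; 9 propiolic acid
Product: 10 {3-[(2S)-but-3-en-2-yloxy]-6-(4-methoxy-4-oxobutyl)-2,4-dimethylphenyl}methyl prop-2-ynoate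
Conditions: DCC, DMAP (5 mol%), CH2Cl2, −20 → 0 °C
Reagents that add atoms: none
Why: Steglich esterification of the primary benzylic alcohol; low temperature and catalytic DMAP limit amine addition to the ynoate.

Step 7
Reactants: 10 {3-[(2S)-but-3-en-2-yloxy]-6-(4-methoxy-4-oxobutyl)-2,4-dimethylphenyl}methyl prop-2-ynoate
Product: 11 {3-[(2S)-but-3-en-2-yloxy]-6-(4-methoxy-4-oxobutyl)-2,4-dimethylphenyl}methyl (2E)-3-(4,4,5,5-tetramethyl-1,3,2-dioxaborolan-2-yl)prop-2-enoate
Conditions: B2pin2 (1.1 equiv), CuCl (5 mol%), Xantphos (5 mol%), NaOtBu (10 mol%), MeOH (2 equiv), THF, rt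
Reagents that add atoms: bis(pinacolato)diboron CC1(C)OB(OC1(C)C)B1OC(C)(C)C(C)(C)O1
Why: Copper-catalysed conjugate borylation and protonation of the ynoate (a formal hydroboration); syn addition puts boron on the terminal carbon trans to the ester, which is also the thermodynamic (E)-isomer, and the unactivated alkene is inert.

Step 8
Reactants: 11 {3-[(2S)-but-3-en-2-yloxy]-6-(4-methoxy-4-oxobutyl)-2,4-dimethylphenyl}methyl (2E)-3-(4,4,5,5-tetramethyl-1,3,2-dioxaborolan-2-yl)prop-2-enoate
Product: 13 lactone-fused bicyclo[2.2.2]octenone C31 pinacol boronate, via ortho-dienone 12 (not isolated)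
Conditions: 1,2-dichlorobenzene (0.01 M), BHT (10 mol%), 180 °C, sealed tube, argon
Reagents that add atoms: none
Why: Heating sets up a reversible aromatic [3,3] Claisen shift of the butenyl group to either methyl-bearing ortho carbon; only the C18-alkylated 2,4-cyclohexadienone 12 has diene terminus C25 beside the acrylate tether, and its irreversible intramolecular [4+2] cycloaddition (C25–C30 and C14–C31) drains the equilibrium. The closest known reaction type is the tandem aromatic Claisen rearrangement with Diels–Alder trapping of the ortho-dienone, including chirality transfer from 1-methylallyl aryl ethers. The γ-lactone (C25, C26, O27, C28, C30) closes as the tether ring of the intramolecular Diels–Alder reaction, and the carbocycle C25–C30–C31–C14–C13–C12 closes by the cycloaddition itself, completing the bicyclo[2.2.2]octenone. C18 is set by the chair Claisen transition state with the C23 methyl pseudo-equatorial, which passes the (S) centre of the ether on to C18 and gives the (E)-alkene. C25 and C14 are set by addition of the dienophile to the diene face anti to the butenyl group, that is, syn to methyl C19. C30 and C31 are set by the endo position of the ester carbonyl under C12–C13 and by the (E)-geometry of the borylacrylate, which fixes C28 and boron trans. The step needs regioselectivity, endo selectivity and facial selectivity: the three-atom ester tether can only deliver C30 to C25; the short tether and secondary overlap favour endo; and the face syn to C19 should be preferred because a butenyl chain on the dienophile face would have to fold over the incoming C30–H and the exo boronate, a preference whose size is uncertain. The boronate serves as a masked C31 hydroxyl that should survive the thermolysis.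

Step 9
Reactants: 13 lactone-fused bicyclo[2.2.2]octenone C31 pinacol boronate
Product: 14 C31 alcohol of the lactone-fused bicyclo[2.2.2]octenone
Conditions: NaBO3·4H2O, THF/H2O (1:1), rt
Reagents that add atoms: sodium perborate [Na+].[Na+].O[B-]1(O)OO[B-](O)(O)OO1
Why: Perborate oxidation of the secondary alkylboronate, with 1,2-migration of C31 from boron to oxygen and retention; the mild pH should spare the methyl ester and lactone and avoid retro-aldol of the new β-hydroxy ketone.

Step 10
Reactants: 14 C31 alcohol of the lactone-fused bicyclo[2.2.2]octenone
Product: 15 C31 tert-butyldimethylsilyl ether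
Conditions: TBSOTf, 2,6-lutidine, CH2Cl2, 0 °C
Reagents that add atoms: tert-butyldimethylsilyl trifluoromethanesulfonate CC(C)(C)[Si](C)(C)OS(=O)(=O)C(F)(F)F
Why: Silylation of the hindered secondary alcohol with the silyl triflate masks the β-hydroxy ketone and lactone against retro-aldol, β-elimination and the later oxidations; C16 has no α-hydrogen and lutidine is too weak to enolize the lactone.

Step 11
Reactants: 15 C31 tert-butyldimethylsilyl ether
Product: 16 C9 aldol adduct (methyl 3-hydroxy-3-methylbutanoate side chain)
Conditions: LiN(iPr)2 (1.05 equiv), THF, −78 °C; acetone (3 equiv); AcOH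
Reagents that add atoms: acetone CC(C)=O
Why: Kinetic ester-enolate aldol addition; the open C9 methylene should be deprotonated faster than the neopentyl cage methine C30, and the β-silyloxy lactone is kept at −78 °C throughout.

Step 12
Reactants: 16 C9 aldol adduct (methyl 3-hydroxy-3-methylbutanoate side chain)
Product: 18 isotwistane C22 carbinol, via C22 hydroperoxide 17 (not isolated)
Conditions: Mn(dpm)3 (20 mol%; dpm = 2,2,6,6-tetramethylheptane-3,5-dionate), PhSiH3 (3 equiv), air (slow stream), iPrOH/CH2Cl2, 0 °C → rt; then PPh3
Reagents that add atoms: dioxygen O=O
Why: Mukaiyama-type metal-hydride hydrogen-atom transfer puts hydrogen on C13 and a tertiary radical on C12, which closes 5-exo-trig onto C21 of the butenyl group held beside it (ring C; the cage allows only cis fusion, which sets C12); the C22 radical is trapped by O2 and the hydroperoxide reduced by PPh3. The disubstituted butenyl alkene is a much poorer hydrogen-atom acceptor than the trisubstituted C12=C13; the C21 outcome is not relied on.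

Step 13
Reactants: 18 isotwistane C22 carbinol
Product: 19 lactol triol (C8 primary alcohol, C2 and C22 carbinols, C28 lactol)
Conditions: iBu2AlH (7 equiv), CH2Cl2, −78 → −40 °C; aq. potassium sodium tartrate
Reagents that add atoms: none
Why: Aluminium hydride reduction takes the methyl ester to the primary alcohol while the γ-lactone stops at the lactol as its aluminium hemiacetal; since no hydride tells the ester from the lactone, both are reduced and the lactone is restored in step 14, where any C8 aldehyde-level or C16 carbinol material also converges.

Step 14
Reactants: 19 lactol triol (C8 primary alcohol, C2 and C22 carbinols, C28 lactol)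
Product: 20 β-hydroxy aldehyde with C22 methyl ketone and restored γ-lactone
Conditions: Dess–Martin periodinane (5 equiv), CH2Cl2, 0 °C → rt
Reagents that add atoms: none
Why: Dess–Martin oxidation converts the primary alcohol to the aldehyde, the C22 carbinol to the methyl ketone and the lactol to the lactone in one operation; the tertiary alcohol and the silyl ether are inert.

Step 15
Reactants: 20 β-hydroxy aldehyde with C22 methyl ketone and restored γ-lactone
Product: 21 α-isopropylidene aldehyde (C9=C2)
Conditions: TsOH·H2O (10 mol%), toluene, 4 Å MS, 40 °C
Reagents that add atoms: none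
Why: Acid-catalysed dehydration of the tertiary β-hydroxy aldehyde, the second half of an aldol condensation; conjugation with the aldehyde directs the alkene to C9=C2 and erases the C9 stereocentre.

Step 16
Reactants: 21 α-isopropylidene aldehyde (C9=C2)
Product: 22 methyl (2Z)-dienoate
Conditions: (CF3CH2O)2P(O)CH2CO2Me, KN(SiMe3)2, 18-crown-6, THF, −78 °C
Reagents that add atoms: methyl bis(2,2,2-trifluoroethyl)phosphonoacetate COC(=O)CP(=O)(OCC(F)(F)F)OCC(F)(F)F
Why: Still–Gennari olefination; fast elimination from the kinetic adduct gives the (Z)-enoate needed for lactonization, and the stabilized phosphonate anion reacts with the aldehyde only, being too weakly basic to enolize the ketone or the lactone.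

Step 17
Reactants: 22 methyl (2Z)-dienoate
Product: 24 (2Z)-dienoic acid, via ring-opened dilithium hydroxy dicarboxylate 23 (not isolated)
Conditions: LiOH·H2O (5 equiv), THF/MeOH/H2O, 0 °C → rt; then 1 M HCl to pH 2
Reagents that add atoms: lithium hydroxide [Li+].[OH-]
Why: Saponification of the methyl ester; the γ-lactone is expected to open reversibly to 23 and to reclose on acidification because the hydroxy acid sits on a rigid cage. C21, α to the ketone, equilibrates under these conditions.

Step 18
Reactants: 24 (2Z)-dienoic acid
Product: 25 C31-silylated spirolactone (rings A and B closed)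
Conditions: Me2AlCl (3.5 equiv), CH2Cl2, −78 → 0 °C; aq. potassium sodium tartrate
Reagents that add atoms: none
Why: Proposed new method: Me2AlCl turns the acid into an aluminium carboxylate, so that no proton is left to add to the diene, and activates the C22 ketone; the tetrasubstituted C9=C2 alkene attacks C22 through C9 in a six-membered chair (ring B) and the tertiary C2 cation is captured by the (Z)-carboxylate oxygen (ring A), which is a ketone Prins cyclization ended by lactonization. The closest known reaction types are alkylaluminium-halide-promoted intramolecular Prins and carbonyl-ene cyclizations of keto-olefins and cation–olefin cyclizations terminated by a carboxylic acid. C22 should be set by the ketone methyl taking the equatorial site of the cage-imposed chair (O24 axial, on the face of C25), and C9 by an antiperiplanar arrangement of C9=C2 and the aluminium-bound carbonyl that leaves C8 equatorial; only the C21 epimer with the acetyl group cis to C11 can reach this chair.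

Step 19
Reactants: 25 C31-silylated spirolactone (rings A and B closed)
Product: 26 target CNP0360620.3
Conditions: HF·pyridine, pyridine/THF, 0 °C → rt
Reagents that add atoms: none
Why: Fluoride cleavage of the silyl ether under buffered, mildly acidic conditions, which avoids the retro-aldol and β-elimination that a basic fluoride source could trigger at C31.

## Compound list

1 | 2,6-dimethylphenol | Cc1cccc(C)c1O | starting material
2 | succinic anhydride | O=C1CCC(=O)O1 | starting material
3 | 4-(4-hydroxy-3,5-dimethylphenyl)-4-oxobutanoic acid | Cc1cc(C(=O)CCC(=O)O)cc(C)c1O | intermediate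
4 | methyl 4-(4-hydroxy-3,5-dimethylphenyl)butanoate | COC(=O)CCCc1cc(C)c(O)c(C)c1 | intermediate
5 | methyl 4-(2-formyl-4-hydroxy-3,5-dimethylphenyl)butanoate | COC(=O)CCCc1cc(C)c(O)c(C)c1C=O | intermediate
6 | (R)-but-3-en-2-ol | C=C[C@@H](C)O | starting material
7 | methyl 4-{4-[(2S)-but-3-en-2-yloxy]-2-formyl-3,5-dimethylphenyl}butanoate | C=C[C@H](C)Oc1c(C)cc(CCCC(=O)OC)c(C=O)c1C | intermediate
8 | methyl 4-{4-[(2S)-but-3-en-2-yloxy]-2-(hydroxymethyl)-3,5-dimethylphenyl}butanoate | C=C[C@H](C)Oc1c(C)cc(CCCC(=O)OC)c(CO)c1C | intermediate
9 | propiolic acid | C#CC(=O)O | starting material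
10 | {3-[(2S)-but-3-en-2-yloxy]-6-(4-methoxy-4-oxobutyl)-2,4-dimethylphenyl}methyl prop-2-ynoate | C=C[C@H](C)Oc1c(C)cc(CCCC(=O)OC)c(COC(=O)C#C)c1C | intermediate
11 | {3-[(2S)-but-3-en-2-yloxy]-6-(4-methoxy-4-oxobutyl)-2,4-dimethylphenyl}methyl (2E)-3-(pinacolboryl)prop-2-enoate (key-step precursor) | C=C[C@H](C)Oc1c(C)cc(CCCC(=O)OC)c(COC(=O)/C=C/B2OC(C)(C)C(C)(C)O2)c1C | intermediate
12 | (6R)-6-[(2E)-but-2-enyl]-2,6-dimethyl-4-(4-methoxy-4-oxobutyl)-5-{[(2E)-3-(pinacolboryl)acryloyloxy]methyl}cyclohexa-2,4-dien-1-one | C/C=C/C[C@@]1(C)C(=O)C(C)=CC(CCCC(=O)OC)=C1COC(=O)/C=C/B2OC(C)(C)C(C)(C)O2 | intermediate (not isolated)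
13 | lactone-fused bicyclo[2.2.2]oct-5-en-2-one: methyl butanoate chain on C12, (E)-but-2-enyl on C18 syn to the C12=C13 bridge, lactone carbonyl C28 syn to that bridge, pinacolboryl on C31 anti to it | COC(=O)CCCC1=C[C@]2(C)C(=O)[C@](C)(C/C=C/C)[C@]13COC(=O)[C@@H]3[C@H]2B4OC(C)(C)C(C)(C)O4 | intermediate
14 | C31 alcohol of 13 (hydroxyl in place of boron, same configuration) | COC(=O)CCCC1=C[C@]2(C)C(=O)[C@](C)(C/C=C/C)[C@]13COC(=O)[C@@H]3[C@H]2O | intermediate
15 | C31 tert-butyldimethylsilyl ether of 14 | COC(=O)CCCC1=C[C@]2(C)C(=O)[C@](C)(C/C=C/C)[C@]13COC(=O)[C@@H]3[C@H]2O[Si](C)(C)C(C)(C)C | intermediate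
16 | aldol adduct of 15: C9 carries a 2-hydroxypropan-2-yl group (C9 epimers) | COC(=O)C(C(C)(C)O)CCC1=C[C@]2(C)C(=O)[C@](C)(C/C=C/C)[C@]13COC(=O)[C@@H]3[C@H]2O[Si](C)(C)C(C)(C)C | intermediate
17 | isotwistane C22 hydroperoxide (ring C closed through C12–C21; C9 and C22 epimers) | COC(=O)C(C(C)(C)O)CC[C@]12C[C@]3(C)C(=O)[C@](C)(C[C@H]1C(C)OO)[C@]24COC(=O)[C@@H]4[C@H]3O[Si](C)(C)C(C)(C)C | intermediate (not isolated)
18 | isotwistane C22 carbinol (C9 and C22 epimers) | COC(=O)C(C(C)(C)O)CC[C@]12C[C@]3(C)C(=O)[C@](C)(C[C@H]1C(C)O)[C@]24COC(=O)[C@@H]4[C@H]3O[Si](C)(C)C(C)(C)C | intermediate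
19 | lactol triol: C8 primary alcohol, C2 tertiary and C22 secondary carbinols, C28 lactol | OCC(C(C)(C)O)CC[C@]12C[C@]3(C)C(=O)[C@](C)(C[C@H]1C(C)O)[C@]24COC(O)[C@@H]4[C@H]3O[Si](C)(C)C(C)(C)C | intermediate
20 | β-hydroxy aldehyde: C8 aldehyde, C2 tertiary carbinol, C22 methyl ketone, γ-lactone | O=CC(C(C)(C)O)CC[C@]12C[C@]3(C)C(=O)[C@](C)(C[C@H]1C(C)=O)[C@]24COC(=O)[C@@H]4[C@H]3O[Si](C)(C)C(C)(C)C | intermediate
21 | α-isopropylidene aldehyde (C9=C2, C8 aldehyde) | O=CC(=C(C)C)CC[C@]12C[C@]3(C)C(=O)[C@](C)(C[C@H]1C(C)=O)[C@]24COC(=O)[C@@H]4[C@H]3O[Si](C)(C)C(C)(C)C | intermediate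
22 | methyl (2Z)-dienoate (C7=C8 Z, C9=C2) | COC(=O)/C=C\C(=C(C)C)CC[C@]12C[C@]3(C)C(=O)[C@](C)(C[C@H]1C(C)=O)[C@]24COC(=O)[C@@H]4[C@H]3O[Si](C)(C)C(C)(C)C | intermediate
23 | dilithium salt of the dienoate with the γ-lactone opened (C26 hydroxymethyl, C28 carboxylate) | [Li+].[Li+].[O-]C(=O)/C=C\C(=C(C)C)CC[C@]12C[C@]3(C)C(=O)[C@](C)(C[C@H]1C(C)=O)[C@@]2(CO)[C@H](C([O-])=O)[C@H]3O[Si](C)(C)C(C)(C)C | intermediate (not isolated)
24 | (2Z)-dienoic acid | OC(=O)/C=C\C(=C(C)C)CC[C@]12C[C@]3(C)C(=O)[C@](C)(C[C@H]1C(C)=O)[C@]24COC(=O)[C@@H]4[C@H]3O[Si](C)(C)C(C)(C)C | intermediate
25 | C31 tert-butyldimethylsilyl ether of the target | CC1(C)OC(=O)C=C[C@]12CC[C@]13C[C@]4(C)C(=O)[C@](C)(C[C@H]1[C@@]2(C)O)[C@]31COC(=O)[C@@H]1[C@H]4O[Si](C)(C)C(C)(C)C | intermediate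
26 | CNP0360620.3 | CC1(C)OC(=O)C=C[C@]12CC[C@]13C[C@]4(C)C(=O)[C@](C)(C[C@H]1[C@@]2(C)O)[C@]31COC(=O)[C@@H]1[C@H]4O | target

## Step count and least certain steps

Total: 19 steps. Longest linear sequence: 19 steps from 1; compounds 2, 6 and 9 are commercial and enter directly.

**Step 18 (labelled step).** The most likely failure is that the alkene attacks the ketone too slowly, so that lactonization without C–C bond formation or ene-type proton loss to an isopropenyl group takes over. A second risk is closure through the wrong face of C9: allylic strain between the C2 methyl and C10 argues for the arrangement with C2 equatorial. The bond joins a quaternary to a fully substituted carbon, and the diene is deactivated by the carboxyl group. Material with the wrong C21 configuration cannot close; it would have to be recovered and re-equilibrated with base.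

The fallback uses known chemistry and sets out from 20. Still–Gennari olefination of 20 would give the methyl (Z)-δ-hydroxy enoate F1, which lactonizes with loss of methanol to the 5-substituted 6,6-dimethyl-5,6-dihydropyran-2-one F2. An intramolecular vinylogous aldol addition (KOtBu cat., tBuOH/THF, 0 °C) would then generate the cyclic dienolate by γ-deprotonation. C9 is the only dienolate carbon that can reach C22 in a six-membered ring, and the reversible addition lets C9, C22 and C21 settle together. The fallback rejoins the route at 25 and skips steps 15–17.

**Step 8 (key step).** The most likely failure is insufficient facial discrimination between methyl and butenyl on C18 in the cycloaddition, giving the diastereomer that cannot form ring C. Some loss of enantiopurity through a boat Claisen transition state at 180 °C is also possible. The two groups differ only beyond the first carbon.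

The fallback enlarges the migrating group temporarily and sets out from 5. Mitsunobu coupling with (R)-3-bromobut-3-en-2-ol (from Corey–Bakshi–Shibata reduction of 3-bromobut-3-en-2-one) would give the bromo ether aldehyde F3. Borohydride reduction would give the benzylic alcohol F4, esterification with 9 the propiolate F5, and copper-catalysed borylation the borylacrylate F6. Thermolysis would give the adduct F7, whose 2-bromobut-2-enyl group is β-branched and should direct the dienophile more firmly to the methyl face. Hydrodebromination with retention of alkene geometry (Pd(PPh3)4, HCO2H, Et3N) rejoins the route at 13.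

**Step 12.** The most likely failure is capture of the tertiary C12 radical by oxygen before it cyclizes, which would hydrate C12 and leave ring C open. Oxygen trapping of tertiary radicals is close in rate to a 5-exo closure.

The fallback separates C–C bond formation from oxygenation and sets out from 16. A cobalt-catalysed hydrogen-atom-transfer cycloisomerization under argon (Co(salen)Cl-type catalyst, PhSiH3 cat.) would close ring C and end by hydrogen loss from C23, giving the C21 vinyl compound F8. Wacker oxidation (PdCl2, CuCl, O2, DMF/H2O) would give the methyl ketone F9. Step 13 applied to F9 reduces the ketone together with the ester and lactone, and the route is rejoined at 19.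

**Step 4.** The most likely failure is ionization or SN2′ attack on the allylic oxyphosphonium ion together with slow coupling of the di-ortho-substituted phenol, which would erode enantiopurity and conversion.

The fallback moves the substitution to a propargylic centre and sets out from 5. Mitsunobu coupling with (R)-but-3-yn-2-ol, which has no allylic transposition pathway, would give the (S)-alkynyl ether F10. Lindlar semi-hydrogenation (H2, Pd/CaCO3 poisoned with Pb(OAc)2, quinoline) rejoins the route at 7.

## Further compounds

F1 | step 18 | methyl (2Z)-5-hydroxy-5-methylhex-2-enoate carrying the isotwistane ethyl chain on C9 (open hydroxy enoate) | COC(=O)/C=C\C(CC[C@]12C[C@]3(C)C(=O)[C@](C)(C[C@H]1C(C)=O)[C@]24COC(=O)[C@@H]4[C@H]3O[Si](C)(C)C(C)(C)C)C(C)(C)O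
F2 | step 18 | 5-substituted 6,6-dimethyl-5,6-dihydro-2H-pyran-2-one with the C22 methyl ketone still open | O=C1C=CC(CC[C@]23C[C@]4(C)C(=O)[C@](C)(C[C@H]2C(C)=O)[C@]35COC(=O)[C@@H]5[C@H]4O[Si](C)(C)C(C)(C)C)C(C)(C)O1
F3 | step 8 | methyl 4-{4-[(2S)-3-bromobut-3-en-2-yloxy]-2-formyl-3,5-dimethylphenyl}butanoate | C=C(Br)[C@H](C)Oc1c(C)cc(CCCC(=O)OC)c(C=O)c1C
F4 | step 8 | methyl 4-{4-[(2S)-3-bromobut-3-en-2-yloxy]-2-(hydroxymethyl)-3,5-dimethylphenyl}butanoate | C=C(Br)[C@H](C)Oc1c(C)cc(CCCC(=O)OC)c(CO)c1C
F5 | step 8 | bromo analogue of 10 (prop-2-ynoate ester) | C=C(Br)[C@H](C)Oc1c(C)cc(CCCC(=O)OC)c(COC(=O)C#C)c1C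
F6 | step 8 | bromo analogue of 11 ((2E)-3-(pinacolboryl)prop-2-enoate ester) | C=C(Br)[C@H](C)Oc1c(C)cc(CCCC(=O)OC)c(COC(=O)/C=C/B2OC(C)(C)C(C)(C)O2)c1C
F7 | step 8 | bromo analogue of 13 (2-bromobut-2-enyl group on C18) | COC(=O)CCCC1=C[C@]2(C)C(=O)[C@](C)(C/C(Br)=C/C)[C@]13COC(=O)[C@@H]3[C@H]2B4OC(C)(C)C(C)(C)O4
F8 | step 12 | isotwistane with a vinyl group on C21 (C22=C23) and the aldol side chain | COC(=O)C(C(C)(C)O)CC[C@]12C[C@]3(C)C(=O)[C@](C)(C[C@H]1C=C)[C@]24COC(=O)[C@@H]4[C@H]3O[Si](C)(C)C(C)(C)C
F9 | step 12 | isotwistane C22 methyl ketone with the aldol side chain | COC(=O)C(C(C)(C)O)CC[C@]12C[C@]3(C)C(=O)[C@](C)(C[C@H]1C(C)=O)[C@]24COC(=O)[C@@H]4[C@H]3O[Si](C)(C)C(C)(C)C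
F10 | step 4 | methyl 4-{4-[(2S)-but-3-yn-2-yloxy]-2-formyl-3,5-dimethylphenyl}butanoate | C#C[C@H](C)Oc1c(C)cc(CCCC(=O)OC)c(C=O)c1C
A1 | alternative 1 | isotwistane with ring B ketone at C22, phenylsulfonyl at C11, silyl ether at C26 and dioxolane at C31 | O=C1CC[C@H](S(=O)(=O)c2ccccc2)[C@]23C[C@]4(C)C(=O)[C@](C)(C[C@@H]12)[C@@]3(CO[Si](C)(C)C(C)(C)C)CC45OCCO5
A2 | alternative 1 | divinyl ketone | C=CC(=O)C=C
A3 | alternative 1 | bicyclo[2.2.2]octanone with exocyclic (phenylsulfonyl)methylidene at C12, silyl ether at C26 and dioxolane at C31 | CC1C(=O)[C@@]2(C)CC(=CS(=O)(=O)c3ccccc3)[C@]1(CO[Si](C)(C)C(C)(C)C)CC24OCCO4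
A4 | alternative 2 | bicyclo[3.2.1]octan-8-one ketol (rings C and D) | COC(=O)[C@]12C[C@H](C)[C@@H](O)[C@](C)(C[C@H]1C(C)=C)C2=O
A5 | alternative 2 | methacrolein | CC(=C)C=O
A6 | alternative 2 | methyl 3-methyl-2-oxo-5-(prop-1-en-2-yl)cyclopentane-1-carboxylate | COC(=O)C1C(=O)C(C)C[C@H]1C(C)=C
A7 | alternative 3 | spiro α,α-dichlorocyclobutanone at C25 | COC(=O)[C@]12C[C@@](C)(COCc3ccc(OC)cc3)C(=O)[C@](C)(C[C@H]1C4(C)OCCO4)[C@]25CC(=O)C5(Cl)Cl
A8 | alternative 3 | dichloroketene | ClC(Cl)=C=O
A9 | alternative 3 | bicyclo[3.2.1]octane with exocyclic C25=C26 methylene | COC(=O)[C@]12C[C@@](C)(COCc3ccc(OC)cc3)C(=O)[C@](C)(C[C@H]1C4(C)OCCO4)C2=C
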